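**Retrosynthetic overview**
- The target is reached last by hydroboration–oxidation of a Δ5 spiro-diolide, which sets C5 and C6.
- The tetrahydrofuran ring comes from C13–O closure of a 9-hydroxy lactone (trivalent-iodine umpolung); that side chain comes from a C9 spiro-epoxide and α-methylene-γ-butyrolactone (radical addition).
- Ring A (the bridged 19,20-lactone, C4) comes from intramolecular α-alkylation of a lactone dienolate; C8 and C9 are set beforehand on a bicyclic keto ene-lactone.
- That bicycle (C10, the first stereocentre) comes from an achiral 2-allyl-2-(acyloxymethyl)cyclohexane-1,3-dione by a chiral-ammonium-catalysed desymmetrising intramolecular Horner–Wadsworth–Emmons reaction.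
- Ring order: ring B (bought as the dione), then the δ-lactone ring, ring A, the tetrahydrofuran ring; the γ-lactone is brought in preformed.

Assumption: the target is made exactly as drawn (H-5 on the face of the lactone CH2, rings A and B cis-fused); locants from compound 18 on use labdane numbering (C17 methyl on C8, C18 methyl on C4, C19 lactone carbonyl on C4, C20 lactone CH2 on C10, side chain C11–C16).

Step 1
Reactants: 1 cyclohexane-1,3-dione; 2 allyl bromide
Product: 3 2-allylcyclohexane-1,3-dione
Conditions: KOH, H2O, Cu powder (cat.), rt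
Reagents that add atoms: none
Why: C-alkylation of the dione enolate by the soft allyl electrophile in water gives the 2-allyl dione (enolate alkylation, no stereocentre).

Step 2
Reactants: 3 2-allylcyclohexane-1,3-dione; 4 formaldehyde
Product: 5 2-allyl-2-(hydroxymethyl)cyclohexane-1,3-dione
Conditions: 37% aq. HCHO, Et3N (10 mol %), THF, 0 °C to rt
Reagents that add atoms: none
Why: Aldol addition of the acidic C2–H to formaldehyde (hydroxymethylation) gives the achiral quaternary dione, excess formaldehyde holding back the retro-aldol.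

Step 3
Reactants: 5 2-allyl-2-(hydroxymethyl)cyclohexane-1,3-dione; 6 2-(diethoxyphosphoryl)acetic acid
Product: 7 (1-allyl-2,6-dioxocyclohexyl)methyl 2-(diethoxyphosphoryl)acetate
Conditions: N,N'-dicyclohexylcarbodiimide, 4-(dimethylamino)pyridine (5 mol %), CH2Cl2, 0 °C to rt
Reagents that add atoms: none
Why: Steglich esterification of the primary alcohol; the product keeps its mirror plane and is still achiral.

Step 4
Reactants: 7 (1-allyl-2,6-dioxocyclohexyl)methyl 2-(diethoxyphosphoryl)acetate
Product: 8 (8aS)-8a-allyl-6,7-dihydro-1H-isochromene-3,8(5H,8aH)-dione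
Conditions: 1-(9-anthracenylmethyl)-9-deoxy-9-epi-9-{3-[3,5-bis(trifluoromethyl)phenyl]ureido}cinchoninium or -cinchonidinium bromide (10 mol %; the pseudoenantiomer that gives the 8aS lactone), Cs2CO3 (powder), toluene, −20 °C
Reagents that add atoms: none
Why: Proposed new method: catalytic enantioselective desymmetrising intramolecular Horner–Wadsworth–Emmons lactone formation, in which the chiral ammonium ion pairs with the phosphonate carbanion formed at the solid–liquid interface while its urea binds one of the two enantiotopic ketones, so that addition and phosphate loss occur at that carbonyl only and fix C8a (labdane C10) as S; closest known reaction types are base-mediated intramolecular HWE closure of β-(phosphonoacetoxy) ketones to 5,6-dihydropyran-2-ones and phase-transfer HWE desymmetrisation of 4-substituted cyclohexanones, known only with modest selectivity and not for 1,3-diones.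

Step 5
Reactants: 8 (8aS)-8a-allyl-6,7-dihydro-1H-isochromene-3,8(5H,8aH)-dione; 4 formaldehyde (as paraformaldehyde)
Product: 9 (8aS)-8a-allyl-7-methylene-6,7-dihydro-1H-isochromene-3,8(5H,8aH)-dione
Conditions: (CH2O)n, iPr2NH2+ CF3CO2− (1 equiv), CF3CO2H (10 mol %), THF, reflux
Reagents that add atoms: none
Why: Mannich-type α-methylenation at the only enolisable α-carbon of the ketone (the other is quaternary); the lactone does not enolise under these conditions.

Step 6
Reactants: 9 (8aS)-8a-allyl-7-methylene-6,7-dihydro-1H-isochromene-3,8(5H,8aH)-dione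
Product: 11 (7R,8aS)-8a-allyl-7-methyl-6,7-dihydro-1H-isochromene-3,8(5H,8aH)-dione, via lithium enolate 10 (not isolated)
Conditions: LiB(sBu)3H (1.05 equiv), THF, −78 °C; then 2,6-di-tert-butyl-4-methylphenol, −78 °C
Reagents that add atoms: none
Why: Conjugate hydride addition to the β-unsubstituted exo-methylene ketone (the β,β-disubstituted ene-lactone and the allyl group are inert) gives the enolate, and kinetic protonation by the hindered phenol from the face opposite the quasi-axial angular allyl group places the methyl cis to allyl (7R, the less stable epimer).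

Step 7
Reactants: 11 (7R,8aS)-8a-allyl-7-methyl-6,7-dihydro-1H-isochromene-3,8(5H,8aH)-dione
Product: 13 (7R,8R,8aS)-8a-allyl-7-methyl-5,6,7,8a-tetrahydro-1H-spiro[isochromene-8,2'-oxiran]-3-one, via lithium chlorohydrin alkoxide 12 (not isolated)
Conditions: ClCH2I, MeLi·LiBr, THF, −78 °C to rt
Reagents that add atoms: chloroiodomethane, ClCI
Why: Chloromethyllithium adds to the ketone faster than to the conjugated lactone, from the face anti to both the angular allyl and the neighbouring methyl (axial attack as on Wieland–Miescher-type ketones), and the alkoxide closes to the epoxide on warming, which sets C8 (labdane C9) with its CH2 trans to allyl and its oxygen cis to the methyl.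

Step 8
Reactants: 13 (7R,8R,8aS)-8a-allyl-7-methyl-5,6,7,8a-tetrahydro-1H-spiro[isochromene-8,2'-oxiran]-3-one
Product: 15 (7R,8R,8aS)-8a-allyl-4,7-dimethyl-4,6,7,8a-tetrahydro-1H-spiro[isochromene-8,2'-oxiran]-3-one (both C4 epimers), via lithium dienolate 14 (not isolated)
Conditions: LiN(iPr)2, THF/DMPU, −78 °C; then MeI
Reagents that add atoms: iodomethane, CI
Why: γ-Deprotonation of the ene-lactone and methylation of the extended enolate at its α-carbon (deconjugative α-alkylation) installs the C4 methyl and moves the alkene to C4a=C5; the new centre is a mixture that is planarised again in step 10.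

Step 9
Reactants: 15 (7R,8R,8aS)-8a-allyl-4,7-dimethyl-4,6,7,8a-tetrahydro-1H-spiro[isochromene-8,2'-oxiran]-3-one (both C4 epimers)
Product: 17 (7R,8R,8aS)-8a-(3-iodopropyl)-4,7-dimethyl-4,6,7,8a-tetrahydro-1H-spiro[isochromene-8,2'-oxiran]-3-one (both C4 epimers), via alkylzirconocene chloride 16 (not isolated)
Conditions: Cp2Zr(H)Cl, THF, rt; then I2, 0 °C
Reagents that add atoms: iodine, II
Why: Anti-Markovnikov hydrozirconation of the terminal alkene (the trisubstituted ring alkene, epoxide and lactone are left alone) and iodinolysis of the C–Zr bond give the primary iodide.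

Step 10
Reactants: 17 (7R,8R,8aS)-8a-(3-iodopropyl)-4,7-dimethyl-4,6,7,8a-tetrahydro-1H-spiro[isochromene-8,2'-oxiran]-3-one (both C4 epimers)
Product: 18 (4S,8R,9R,10S)-9,11-epoxy-12,13,14,15,16-pentanorlabd-5-en-19,20-olide
Conditions: KN(SiMe3)2, THF, −78 to 0 °C
Reagents that add atoms: none
Why: Removal of the acidic allylic α-H regenerates the dienolate, whose α-carbon displaces the iodide (6-enolexo-exo-tet alkylation) to close ring A as the bridged 3-oxabicyclo[3.3.1]nonan-2-one; the tether from C10 can reach only one face of C4, so C4 is necessarily S with the lactone carbonyl on the face of C20.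

Step 11
Reactants: 18 (4S,8R,9R,10S)-9,11-epoxy-12,13,14,15,16-pentanorlabd-5-en-19,20-olide; 19 α-methylene-γ-butyrolactone
Product: 21 (4S,8R,9R,10S)-9-hydroxylabd-5-ene-19,20:16,15-diolide (both C13 epimers), via iodohydrin 20 (not isolated)
Conditions: LiI, AcOH, THF, rt; then (Me3Si)3SiH, azobisisobutyronitrile, toluene, 80 °C (19 in fivefold excess)
Reagents that add atoms: none
Why: Iodide opens the epoxide at its CH2 (SN2), and the primary β-hydroxyalkyl radical made from the iodohydrin adds to the exo-methylene lactone (Giese addition) before taking H from the silane; C13 is formed unselectively and is planarised in step 12.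

Step 12
Reactants: 21 (4S,8R,9R,10S)-9-hydroxylabd-5-ene-19,20:16,15-diolide (both C13 epimers)
Product: 23 (4S,8R,9R,10S,13R)-9,13-epoxylabd-5-ene-19,20:16,15-diolide, via silyl ketene acetal 22 (not isolated)
Conditions: LiN(iPr)2 (2.3 equiv), Me3SiCl, THF, −78 to 0 °C; then PhI(OCOCF3)2, CH2Cl2, −78 to −20 °C
Reagents that add atoms: none
Why: Proposed new method: intramolecular capture of a lactone enolonium by a tertiary silyl ether, in which the silyl ketene acetal attacks trivalent iodine to give an O-bound aryl-λ3-iodanyl enolate that is electrophilic at C13, the 9-O–Si oxygen attacks C13 in a 5-exo mode with loss of PhI and Me3SiOCOCF3 to form the tetrahydrofuran, and the bulky iodanyl-bearing carbonyl flank turns away from quaternary C10 toward C8, which places C16 cis to C8 (13R); closest known reaction type is α-oxygenation of silyl enol ethers and lactone silyl ketene acetals by trivalent-iodine reagents with external oxygen nucleophiles, not yet shown for ring closure by a tertiary alcohol derivative onto a fully substituted carbon.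

Step 13
Reactants: 23 (4S,8R,9R,10S,13R)-9,13-epoxylabd-5-ene-19,20:16,15-diolide
Product: 25 (4S,5S,6R,8R,9R,10S,13R)-6-hydroxy-9,13-epoxylabdane-19,20:16,15-diolide (CNP0393616.2), via alkylborane 24 (not isolated)
Conditions: BH3·THF, THF, 0 °C to rt; then 30% H2O2, NaOAc, H2O, 0 °C
Reagents that add atoms: hydrogen peroxide, OO
Why: Hydroboration–oxidation adds H and OH syn with boron at the less substituted C6; the borane comes from the face of the flat lactone bridge (one syn-axial H) and not from the face of the (CH2)3 bridge (two syn-axial H plus the C8 methyl), giving H-5 and 6-OH both on the face of C20 (5S,6R), while the lactones survive BH3 at this temperature.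

**Compound list**
1 | cyclohexane-1,3-dione | O=C1CCCC(=O)C1 | starting material
2 | allyl bromide | C=CCBr | starting material
3 | 2-allylcyclohexane-1,3-dione | C=CCC1C(=O)CCCC1=O | intermediate
4 | formaldehyde | C=O | starting material
5 | 2-allyl-2-(hydroxymethyl)cyclohexane-1,3-dione | C=CCC1(CO)C(=O)CCCC1=O | intermediate
6 | 2-(diethoxyphosphoryl)acetic acid | CCOP(=O)(CC(=O)O)OCC | starting material
7 | (1-allyl-2,6-dioxocyclohexyl)methyl 2-(diethoxyphosphoryl)acetate | C=CCC1(COC(=O)CP(=O)(OCC)OCC)C(=O)CCCC1=O | intermediate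
8 | (8aS)-8a-allyl-6,7-dihydro-1H-isochromene-3,8(5H,8aH)-dione | O=C1C=C2CCCC(=O)[C@]2(CC=C)CO1 | intermediate
9 | (8aS)-8a-allyl-7-methylene-6,7-dihydro-1H-isochromene-3,8(5H,8aH)-dione | O=C1C=C2CCC(=C)C(=O)[C@]2(CC=C)CO1 | intermediate
10 | lithium (8aS)-8a-allyl-7-methyl-3-oxo-3,5,6,8a-tetrahydro-1H-isochromen-8-olate (enolate) | O=C1C=C2CCC(C)=C([O-])[C@]2(CC=C)CO1.[Li+] | intermediate
11 | (7R,8aS)-8a-allyl-7-methyl-6,7-dihydro-1H-isochromene-3,8(5H,8aH)-dione (methyl cis to allyl) | O=C1C=C2CC[C@@H](C)C(=O)[C@]2(CC=C)CO1 | intermediate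
12 | lithium (7R,8R,8aS)-8a-allyl-8-(chloromethyl)-7-methyl-3-oxo-3,5,6,7,8,8a-hexahydro-1H-isochromen-8-olate | O=C1C=C2CC[C@@H](C)[C@]([O-])(CCl)[C@]2(CC=C)CO1.[Li+] | intermediate
13 | (7R,8R,8aS)-8a-allyl-7-methyl-5,6,7,8a-tetrahydro-1H-spiro[isochromene-8,2'-oxiran]-3-one (oxirane CH2 trans to allyl) | O=C1C=C2CC[C@@H](C)[C@]3(CO3)[C@]2(CC=C)CO1 | intermediate
14 | lithium dienolate of 13 (C3=C4 and C4a=C5, O-lithiated at C3) | [Li+].[O-]C1=CC2=CC[C@@H](C)[C@]3(CO3)[C@]2(CC=C)CO1 | intermediate
15 | (7R,8R,8aS)-8a-allyl-4,7-dimethyl-4,6,7,8a-tetrahydro-1H-spiro[isochromene-8,2'-oxiran]-3-one, both C4 epimers | O=C1C(C)C2=CC[C@@H](C)[C@]3(CO3)[C@]2(CC=C)CO1 | intermediate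
16 | alkylzirconocene chloride from 15 (Cp2ZrCl on the terminal carbon of the former allyl group) | O=C1C(C)C2=CC[C@@H](C)[C@]3(CO3)[C@]2(CCC[Zr](Cl)(C4C=CC=C4)C4C=CC=C4)CO1 | intermediate
17 | (7R,8R,8aS)-8a-(3-iodopropyl)-4,7-dimethyl-4,6,7,8a-tetrahydro-1H-spiro[isochromene-8,2'-oxiran]-3-one, both C4 epimers | O=C1C(C)C2=CC[C@@H](C)[C@]3(CO3)[C@]2(CCCI)CO1 | intermediate
18 | (4S,8R,9R,10S)-9,11-epoxy-12,13,14,15,16-pentanorlabd-5-en-19,20-olide | C[C@@H]1CC=C2[C@]3(CCC[C@]2(C)C(=O)OC3)[C@@]14CO4 | intermediate
19 | α-methylene-γ-butyrolactone (3-methylenedihydrofuran-2(3H)-one) | C=C1CCOC1=O | starting material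
20 | (4S,8R,9R,10S)-9-hydroxy-11-iodo-12,13,14,15,16-pentanorlabd-5-en-19,20-olide | C[C@@H]1CC=C2[C@]3(CCC[C@]2(C)C(=O)OC3)[C@@]1(O)CI | intermediate
21 | (4S,8R,9R,10S)-9-hydroxylabd-5-ene-19,20:16,15-diolide, both C13 epimers | C[C@@H]1CC=C2[C@]3(CCC[C@]2(C)C(=O)OC3)[C@@]1(O)CCC1CCOC1=O | intermediate
22 | (4S,8R,9R,10S)-9,16-bis(trimethylsilyloxy)-15,16-epoxylabda-5,13(16)-dien-19,20-olide (silyl ketene acetal) | C[C@@H]1CC=C2[C@]3(CCC[C@]2(C)C(=O)OC3)[C@@]1(O[Si](C)(C)C)CCC1=C(O[Si](C)(C)C)OCC1 | intermediate
23 | (4S,8R,9R,10S,13R)-9,13-epoxylabd-5-ene-19,20:16,15-diolide | C[C@@H]1CC=C2[C@]3(CCC[C@]2(C)C(=O)OC3)[C@@]12CC[C@]1(CCOC1=O)O2 | intermediate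
24 | (4S,5S,6R,8R,9R,10S,13R)-6-boranyl-9,13-epoxylabdane-19,20:16,15-diolide | C[C@@H]1C[C@@H](B)[C@H]2[C@]3(CCC[C@]2(C)C(=O)OC3)[C@@]12CC[C@]1(CCOC1=O)O2 | intermediate
25 | (4S,5S,6R,8R,9R,10S,13R)-6-hydroxy-9,13-epoxylabdane-19,20:16,15-diolide (CNP0393616.2) | C[C@@H]1C[C@@H](O)[C@H]2[C@]3(CCC[C@]2(C)C(=O)OC3)[C@@]12CC[C@]1(CCOC1=O)O2 | target

Total step count: 13. Longest linear sequence: 13 steps (from 1; all other building blocks are bought).

**Three steps most likely to fail**

Step 4 (proposed new method; selectivity between the two ketones may be low). The fallback uses known chemistry, sets out from 7 and comes back at 8. One ketone of 7 is reduced with BH3·SMe2 and (R)-3,3-diphenyl-1-methyltetrahydro-3H-pyrrolo[1,2-c][1,3,2]oxazaborole (10 mol %, Corey–Bakshi–Shibata reduction), which fixes the carbinol centre; the cis/trans isomers are separated and the isomer [(1S,2S)-1-allyl-2-hydroxy-6-oxocyclohexyl]methyl 2-(diethoxyphosphoryl)acetate F1 is kept. LiCl and DBU in MeCN (Masamune–Roush conditions) then close the lactone onto the remaining ketone to give (8S,8aS)-8a-allyl-8-hydroxy-6,7,8,8a-tetrahydro-1H-isochromen-3(5H)-one F2, and Dess–Martin periodinane oxidises the alcohol to 8.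

Step 10 (the fully substituted dienolate carbon may be too hindered for the bridging alkylation, or γ-alkylation may compete). The fallback reverses the order of the two C–C bonds at C4, sets out from 13 and comes back at 18. Hydrozirconation–iodination of 13 (Cp2Zr(H)Cl, then I2) gives (7R,8R,8aS)-8a-(3-iodopropyl)-7-methyl-5,6,7,8a-tetrahydro-1H-spiro[isochromene-8,2'-oxiran]-3-one F3. KN(SiMe3)2 closes ring A through the less hindered, unmethylated dienolate to (4S,8R,9R,10S)-9,11-epoxy-12,13,14,15,16,18-hexanorlabd-5-en-19,20-olide F4, and bridgehead enolisation with LiN(iPr)2 followed by MeI (retention is enforced by the bicycle) gives 18.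

Step 12 (proposed new method; the silyl ether may not capture the enolonium, or trifluoroacetate may compete). The fallback uses known chemistry, sets out from 21 and comes back at 23. The dianion of 21 (LiN(iPr)2, 2.2 equiv, THF, −78 °C) is brominated with CBr4 to (4S,8R,9R,10S)-13-bromo-9-hydroxylabd-5-ene-19,20:16,15-diolide F5 (both C13 epimers). AgOTf with 2,6-di-tert-butylpyridine in CH2Cl2 then closes the ether by silver-assisted substitution, and 23 is separated from its C13 epimer by chromatography; this route gives no control at C13.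

**Further compounds**
F1 | step 4 | [(1S,2S)-1-allyl-2-hydroxy-6-oxocyclohexyl]methyl 2-(diethoxyphosphoryl)acetate | C=CC[C@]1(COC(=O)CP(=O)(OCC)OCC)[C@@H](O)CCCC1=O
F2 | step 4 | (8S,8aS)-8a-allyl-8-hydroxy-6,7,8,8a-tetrahydro-1H-isochromen-3(5H)-one | O=C1C=C2CCC[C@H](O)[C@]2(CC=C)CO1
F3 | step 10 | (7R,8R,8aS)-8a-(3-iodopropyl)-7-methyl-5,6,7,8a-tetrahydro-1H-spiro[isochromene-8,2'-oxiran]-3-one | O=C1C=C2CC[C@@H](C)[C@]3(CO3)[C@]2(CCCI)CO1
F4 | step 10 | (4S,8R,9R,10S)-9,11-epoxy-12,13,14,15,16,18-hexanorlabd-5-en-19,20-olide | C[C@@H]1CC=C2[C@]3(CCC[C@@H]2C(=O)OC3)[C@@]14CO4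
F5 | step 12 | (4S,8R,9R,10S)-13-bromo-9-hydroxylabd-5-ene-19,20:16,15-diolide, both C13 epimers | C[C@@H]1CC=C2[C@]3(CCC[C@]2(C)C(=O)OC3)[C@@]1(O)CCC1(Br)CCOC1=O
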